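Skeleton numbering used throughout: ring A is C1–C5, C6 is the spiro carbon, ring B is C7–C11, and C14 is the exocyclic methylene carbon.

## Analysis of the target

Compound 25 is a spiro[5.5]undecane (a chamigrane). Ring A is C6–C1H2–C2HBr–C3(CH3)Cl–C4H2–C5H2 and ring B is C6–C7(=C14H2)–C8(=O)–C9H=C10Br–C11(CH3)2, joined at the quaternary carbon C6. There are three stereocentres, C2, C3 and C6. Bromine on C2 and chlorine on C3 are trans; bromine lies on the face of ring A that carries C11 and chlorine on the face that carries C7, so in the chair that keeps C11 equatorial both halogens should be equatorial and the C3 methyl axial. C6 is stereogenic only because each ring is unsymmetrical about it, so any ring A intermediate with a local mirror plane (a plain 3-ketone, for instance) would erase it. The sensitive groups are the β-bromo enone (a vinylogous acyl bromide), the exocyclic enone (a Michael acceptor) and the tertiary chloride beside a secondary bromide, which is prone to elimination. The difficulty lies in building a quaternary spiro centre flanked by the fully substituted C11 and the sp2 carbon C7, in relating it to two remote halogen-bearing centres, and in reaching the ring B oxidation pattern without losing the C10 bromine. The strategy rests on ring B: bromine on C10 beside the gem-dimethyl carbon C11, together with a methylene on C7, is what remains when a bromonium ion is opened at C11 by a C6=C7 alkene and the C7 cation loses a C14 proton. The sp3 C10–Br centre formed in that event can carry the absolute configuration to C6 before C10 becomes trigonal.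

## Retrosynthetic reasoning

The C9=C10 double bond is removed first, 25 going back through selenide 23 to the saturated ketone 21. The β-bromo enone is the most reactive group of 25 and should exist only at the end. A C–H pair is cut rather than the C–Br bond because the bromine is already in place from ring formation. The forward reaction must dehydrogenate next to a bromide that is β to a carbonyl group without expelling it, which rules out a free enolate and points to a syn elimination.

The C8 carbonyl is cut next, 21 to alcohol 20 to alkene 19. C8 is the only allylic carbon of the C7=C14 alkene that bears hydrogen, so an ene-type oxidation has no regiochemical choice. Putting this oxidation after ring A is complete keeps the exocyclic enone away from the hydride and methyl reagents used there.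

In ring A the C3–Cl bond is cut to tertiary alcohol 18 and the C3–CH3 bond to α-bromo ketone 17. A cation at C3 is bridged by the bromine on C2, so chloride can enter only anti to it; the C2 centre thus controls C3. Direct addition of bromine and chloride to a C2=C3 alkene was not chosen: diaxial opening in the half-chair that keeps C11 equatorial would place bromine on the C7 face, the wrong one.

The C2–Br bond is cut to silyl enol ether 15 and from there to enone 14. The enol ether fixes the site of bromination at C2 and, as important, keeps the C1 and C5 arms different, so C6 stays stereogenic. The forward reaction then has to deliver the C2 epimer with bromine on the C11 face; this is the equatorial and more stable one (17), and its axial epimer 16 can be converged on it.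

Ring A is opened at C1=C2 by a retro-aldol condensation, 14 to keto aldehyde 13, which comes by functional-group changes from 12, 11 and acetate 10. The aldehyde carbon sits on the quaternary C6 and cannot enolise, so only one aldol closure is possible.

The key disconnection cuts C6–C11 and C10–Br of 10 to give the acyclic diene 9. One forward event builds ring B, the spiro carbon, the C10 bromide and the C7 methylene. The alkene geometry of 9 decides which arm becomes axial, so C10 and C6 are set relative to each other in a predictable way.

Diene 9 is traced through alcohol 8 and ester 7 to enol triflate 6 (C7–C14 bond), whose geometry comes from chelation in the enolate of β-keto ester 5. Compound 5 is cut at C5–C6 to 3 and bromide 4, and 3 at C8–C9 to 1 and 2. These are enolate alkylations of an acetoacetate and put little of the route's risk before the key step.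

## Alternatives that were turned down

Alternative 1: Here ring A is halogenated last on a finished spirocycle. The C2–Br bond and a temporary C3–O bond are cut, leading from bromo ether A2 back to hydroxy diene A1, in which C7 carries a tertiary hydroxyl and ring A a C2=C3 alkene. In the forward step an electrophilic bromine source forms the bromonium ion on C2=C3, and the C7 hydroxyl, which can reach C3 only across the ring on the C7 face, opens it and closes a 2-oxabicyclo[2.2.2]octane.
- For: the tether dictates that the heteroatom on C3 sits on the C7 face and bromine on the C11 face, exactly the relation of C2 and C3 to C6 in 25. On this point it is stronger than the chosen route, which relies on an equilibration at C2 and on bromine participation at C3.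
- Against: the step makes no skeletal bond. A1, with its quaternary C6 and the correct C7 carbinol epimer beside a β-bromo enone, must be made as a single enantiomer by chemistry the alternative leaves open. Afterwards the bridge has to be undone in two different ways, C3–O to C3–Cl with retention and C7–O to the C7=C14 alkene, under ionising conditions next to a vinylogous acyl bromide.
- Comparison: it moves the hard problems (spiro centre, absolute configuration, ring B) upstream and adds steps at the end. In place of the tether, the chosen strategy offers one event that builds ring B, the spiro centre and the C10 bromine.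

Alternative 2: Ring A is disconnected at C5–C6 and C1=C2, leading from spiro enedione A5 to the racemic aldehyde A3 and but-3-en-2-one A4. In the forward step a cinchona-type primary amine with an acid co-catalyst turns A3 into its enamine, which erases the racemic centre; Michael addition to A4 sets C6 and aldol condensation closes ring A.
- For: it is catalytic, convergent and short, and reaches a 4,4-disubstituted cyclohexenone equivalent to 14 in far fewer steps. The C10 ketone of A5 is also a better precursor of the C10 vinyl bromide than an sp3 bromide is. On both points it is stronger.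
- Against: the enamine is tetrasubstituted and flanked by the gem-dimethyl carbon, so the Michael step is likely to be slow, and its selectivity has to come from telling a CH2 from a C(CH3)2 group. A5 has neither C14 nor the C8 oxygen, so C7, a neopentyl methylene beside the spiro centre, must be methylenated and C8 oxidised later. The ring A halogenation problem remains exactly as in the chosen route.
- Comparison: in exchange for the brevity, the chosen strategy gives ring B with the C7 methylene and the C10 bromine already in place from the ring closure.

Alternative 3: The C10–C11 bond is cut last. A7 goes back to A6, a cyclohexane that already carries both ring A halogens and, on C6, an isopropenyl group and a bromoynone chain. In the forward step an iron hydride (from an iron tris(β-diketonate) and an arylsilane) gives a hydrogen atom to the isopropenyl methylene, the tertiary C11 radical adds to the bromine-bearing β-carbon C10 of the ynone in a 6-endo-dig closure, and the C9 vinyl radical is reduced.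
- For: the crowded C10–C11 bond is made by a radical, which tolerates congestion, and the β-bromo enone arises directly with no dehydrogenation next to a bromide. On that point it is stronger than the chosen route, whose end game is its weakest part.
- Against: A6 contains all three stereocentres of 25, so the key step controls none of them and the source of the C6 configuration is left open. The radical may close 5-exo onto C9 or abstract bromine from the bromoalkyne or from C2, and the ynone may be reduced by the hydride. A7 still lacks C14, so a methylenation at C7 in the presence of the β-bromo enone follows.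
- Comparison: the chosen strategy offers a key step that creates the spiro centre with absolute control and installs the C7 methylene, at the price of the late dehydrogenation.

Key step: step 7

Remark: the facial sense of the chiral Lewis base on this diene is not known; the antipode that delivers bromine to the Re face of C10 is the one used.

## Route

Step 1
Reactants: 1 methyl acetoacetate; 2 prenyl bromide
Product: 3 methyl 7-methyl-3-oxooct-6-enoate
Conditions: NaH, THF, 0 °C; n-BuLi, 0 °C; then 2, 0 °C to rt; dilute HCl quench
Reagents that add atoms: none
Why: Acetoacetate dianion alkylation: the second deprotonation creates the more reactive terminal carbanion, which takes the allylic bromide at its primary carbon (SN2) and leaves the C6 methylene free for step 2.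

Step 2
Reactants: 3 methyl 7-methyl-3-oxooct-6-enoate; 4 2-(2-bromoethyl)-2-methyl-1,3-dioxolane
Product: 5 methyl 7-methyl-2-[2-(2-methyl-1,3-dioxolan-2-yl)ethyl]-3-oxooct-6-enoate (racemic)
Conditions: NaH, THF/DMF, 0 °C; then 4, NaI (cat.), 60 °C
Reagents that add atoms: none
Why: C-alkylation of the stabilised β-keto ester enolate by a primary halide, helped by Finkelstein exchange to the iodide in the flask; the stereocentre formed here is racemic and disappears in step 3.

Step 3
Reactants: 5 methyl 7-methyl-2-[2-(2-methyl-1,3-dioxolan-2-yl)ethyl]-3-oxooct-6-enoate
Product: 6 methyl (2Z)-7-methyl-2-[2-(2-methyl-1,3-dioxolan-2-yl)ethyl]-3-(trifluoromethanesulfonyloxy)octa-2,6-dienoate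
Conditions: NaH, THF, 0 °C; then PhNTf2, 0 °C to rt
Reagents that add atoms: N-phenylbis(trifluoromethanesulfonimide), O=S(=O)(N(c1ccccc1)S(=O)(=O)C(F)(F)F)C(F)(F)F
Why: O-sulfonylation of the sodium-chelated enolate, in which the enolate oxygen and the ester carbonyl are held on the same side, should give the triflate cis to the ester, that is (Z); this geometry is what later places the C5 arm cis to C8.

Step 4
Reactants: 6 methyl (2Z)-7-methyl-2-[2-(2-methyl-1,3-dioxolan-2-yl)ethyl]-3-(trifluoromethanesulfonyloxy)octa-2,6-dienoate
Product: 7 methyl (2E)-3,7-dimethyl-2-[2-(2-methyl-1,3-dioxolan-2-yl)ethyl]octa-2,6-dienoate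
Conditions: MeZnCl, Pd(PPh3)4 (5 mol %), THF, 50 °C
Reagents that add atoms: methylzinc chloride, C[Zn]Cl
Why: Negishi coupling: oxidative addition of the alkenyl triflate and reductive elimination both go with retention, so the C14 methyl takes the place of the triflate cis to the ester and the (E)-tetrasubstituted enoate should result.

Step 5
Reactants: 7 methyl (2E)-3,7-dimethyl-2-[2-(2-methyl-1,3-dioxolan-2-yl)ethyl]octa-2,6-dienoate
Product: 8 (2E)-3,7-dimethyl-2-[2-(2-methyl-1,3-dioxolan-2-yl)ethyl]octa-2,6-dien-1-ol
Conditions: i-Bu2AlH (2.5 equiv), CH2Cl2, −78 to 0 °C; aqueous potassium sodium tartrate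
Reagents that add atoms: none
Why: 1,2-Reduction of the conjugated ester by the aluminium hydride at low temperature gives the allylic alcohol without touching the alkene geometry or the ketal.

Step 6
Reactants: 8 (2E)-3,7-dimethyl-2-[2-(2-methyl-1,3-dioxolan-2-yl)ethyl]octa-2,6-dien-1-ol
Product: 9 (2E)-3,7-dimethyl-2-[2-(2-methyl-1,3-dioxolan-2-yl)ethyl]octa-2,6-dien-1-yl acetate
Conditions: Ac2O, Et3N, DMAP (cat.), CH2Cl2, 0 °C to rt
Reagents that add atoms: acetic anhydride, CC(=O)OC(C)=O
Why: Acylation; the acetate stops the hydroxyl from acting as a nucleophile in step 7 and withdraws electron density from the tetrasubstituted alkene.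

Step 7
Reactants: 9 (2E)-3,7-dimethyl-2-[2-(2-methyl-1,3-dioxolan-2-yl)ethyl]octa-2,6-dien-1-yl acetate
Product: 10 [(1S,3R)-3-bromo-2,2-dimethyl-6-methylidene-1-[2-(2-methyl-1,3-dioxolan-2-yl)ethyl]cyclohexyl]methyl acetate
Conditions: NBS (1.1 equiv), 3,3′-bis(2,4,6-triisopropylphenyl)-1,1′-binaphthalene-2,2′-diyl N-triflylphosphoramidothioate (10 mol %; the antipode that gives the drawn configuration of 10), toluene/CH2Cl2, −78 °C
Reagents that add atoms: N-bromosuccinimide, O=C1CCC(=O)N1Br
Why: The thiophosphoryl sulfur takes Br+ from NBS and the chiral ion pair passes it to the C10 Re face of the terminal alkene, which is the more accessible of the two and is not deactivated by the allylic acetate; transfer of Br+ between alkenes is reversible, so the hindered C6=C7 alkene does not hold it. The unsymmetrical bromonium ion is opened at tertiary C11, anti to bromine, by C6: attack by C6 and not C7 closes a six-membered ring and puts the charge on C7, remote from the electron-withdrawing acetoxymethyl group. Ring B therefore closes in the 6-endo-trig mode with respect to the C6=C7 alkene, through a chair with bromine equatorial. C10 is set by the catalyst (face of bromonium formation), and C6 is set by the substrate: in the chair the arm trans to C8 on the alkene (C1) becomes equatorial and cis to bromine and the arm cis to C8 (C5) becomes axial, so the (E) geometry turns C10 (R) into C6 (S). The C7 cation then gives up a C14 proton to succinimide anion, which leaves the exocyclic methylene and avoids the strain that an endocyclic C7=C8 alkene would have between the C14 methyl and the arms on C6. The closest known reaction type is the Lewis-base-catalysed enantioselective bromonium-initiated cyclisation of polyprenoids, together with the racemic bromocyclisation of geranyl acetate-type dienes. The step needs site selectivity between the two alkenes, one bromonium face, a chair closure and exocyclic proton loss; the acetate and the steric difference secure the first, the catalyst the second, the lack of any substituent that would favour a boat the third, and the last is the least secured.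

Step 8
Reactants: 10 [(1S,3R)-3-bromo-2,2-dimethyl-6-methylidene-1-[2-(2-methyl-1,3-dioxolan-2-yl)ethyl]cyclohexyl]methyl acetate
Product: 11 [(1S,3R)-3-bromo-2,2-dimethyl-6-methylidene-1-[2-(2-methyl-1,3-dioxolan-2-yl)ethyl]cyclohexyl]methanol
Conditions: K2CO3 (cat.), MeOH, 0 °C to rt
Reagents that add atoms: none
Why: Base-catalysed transesterification frees the neopentyl alcohol; the secondary bromide cannot be displaced by the C1 alkoxide because both sit on the same face of ring B.

Step 9
Reactants: 11 [(1S,3R)-3-bromo-2,2-dimethyl-6-methylidene-1-[2-(2-methyl-1,3-dioxolan-2-yl)ethyl]cyclohexyl]methanol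
Product: 12 (1S,3R)-3-bromo-2,2-dimethyl-6-methylidene-1-[2-(2-methyl-1,3-dioxolan-2-yl)ethyl]cyclohexane-1-carbaldehyde
Conditions: Dess–Martin periodinane, NaHCO3, CH2Cl2, 0 °C to rt
Reagents that add atoms: none
Why: Dess–Martin oxidation of the primary alcohol under buffered conditions; the aldehyde has no α-hydrogen, so C6 cannot epimerise.

Step 10
Reactants: 12 (1S,3R)-3-bromo-2,2-dimethyl-6-methylidene-1-[2-(2-methyl-1,3-dioxolan-2-yl)ethyl]cyclohexane-1-carbaldehyde
Product: 14 (6S,10R)-10-bromo-11,11-dimethyl-7-methylidenespiro[5.5]undec-1-en-3-one, via keto aldehyde 13 (not isolated)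
Conditions: PPTS, acetone/H2O, 55 °C; then KOH, MeOH, 0 °C to rt
Reagents that add atoms: water, O
Why: Acid-catalysed ketal hydrolysis, then intramolecular aldol condensation (the ring-closing half of a Robinson annulation): only the methyl group of the ketone can reach the non-enolisable aldehyde through a six-membered ring, so C1=C2 forms and C6 keeps two different arms.

Step 11
Reactants: 14 (6S,10R)-10-bromo-11,11-dimethyl-7-methylidenespiro[5.5]undec-1-en-3-one
Product: 15 (6S,10R)-10-bromo-11,11-dimethyl-7-methylidene-3-(triethylsilyloxy)spiro[5.5]undec-2-ene
Conditions: Et3SiH, RhCl(PPh3)3 (2 mol %), benzene, 60 °C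
Reagents that add atoms: triethylsilane, CC[SiH](CC)CC
Why: Rhodium-catalysed 1,4-hydrosilylation of the enone delivers hydride to C1 and silicon to oxygen, so the enol ether double bond is fixed at C2=C3; ring A never passes through the symmetric 3-ketone, which would make C6 non-stereogenic.

Step 12
Reactants: 15 (6S,10R)-10-bromo-11,11-dimethyl-7-methylidene-3-(triethylsilyloxy)spiro[5.5]undec-2-ene
Product: 17 (2S,6S,10R)-2,10-dibromo-11,11-dimethyl-7-methylidenespiro[5.5]undecan-3-one, via axial 2-epimer 16 (not isolated)
Conditions: NBS, THF, −78 °C; then LiBr, acetone, rt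
Reagents that add atoms: N-bromosuccinimide, O=C1CCC(=O)N1Br
Why: Electrophilic bromination of the silyl enol ether puts bromine on C2 only; kinetic axial attack is expected to give at least part of the axial epimer 16. Bromide ion then equilibrates C2 by degenerate SN2 exchange, without enolisation towards C4, to the more stable epimer 17, whose bromine is equatorial in the chair that keeps C11 equatorial and C7 axial, that is cis to C11.

Step 13
Reactants: 17 (2S,6S,10R)-2,10-dibromo-11,11-dimethyl-7-methylidenespiro[5.5]undecan-3-one
Product: 18 (2S,3S,6S,10R)-2,10-dibromo-3,11,11-trimethyl-7-methylidenespiro[5.5]undecan-3-ol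
Conditions: Me3Al (4 equiv), toluene, −78 to −20 °C; aqueous potassium sodium tartrate
Reagents that add atoms: trimethylaluminium, C[Al](C)C
Why: Carbonyl methylation with excess trimethylaluminium in a hydrocarbon solvent, where the compression effect of the oxygen-bound aluminium favours axial delivery; the methyl should then be axial and cis to the C2 bromine, the hydroxyl equatorial and trans to it. The reagent is non-basic, which avoids enolisation of the α-bromo ketone, and the cold quench avoids semipinacol ring contraction of the aluminium alkoxide.

Step 14
Reactants: 18 (2S,3S,6S,10R)-2,10-dibromo-3,11,11-trimethyl-7-methylidenespiro[5.5]undecan-3-ol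
Product: 19 (2S,3S,6S,10R)-2,10-dibromo-3-chloro-3,11,11-trimethyl-7-methylidenespiro[5.5]undecane
Conditions: SOCl2, 2,6-di-tert-butyl-4-methylpyridine, CH2Cl2, −40 to 0 °C
Reagents that add atoms: thionyl chloride, O=S(Cl)Cl
Why: Deoxychlorination of a tertiary alcohol through its chlorosulfite with neighbouring-group participation: as the C3–O bond ionises, the C2 bromine bridges the cation on the face opposite the departing oxygen, and chloride opens the bromonium ion at tertiary C3 anti to bromine. Chlorine thus enters where the hydroxyl stood (net retention) and ends trans to bromine; the hindered pyridine takes up HCl so that the C7=C14 alkene is not protonated.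

Step 15
Reactants: 19 (2S,3S,6S,10R)-2,10-dibromo-3-chloro-3,11,11-trimethyl-7-methylidenespiro[5.5]undecane
Product: 20 (2S,3S,6S,10R)-2,10-dibromo-3-chloro-3,11,11-trimethyl-7-methylidenespiro[5.5]undecan-8-ol (both C8 epimers)
Conditions: SeO2 (0.5 equiv), t-BuOOH, CH2Cl2, rt
Reagents that add atoms: selenium dioxide, O=[Se]=O (oxygen donor, regenerated by tert-butyl hydroperoxide, CC(C)(C)OO)
Why: Allylic oxidation by SeO2 (ene reaction at C14, then [2,3]-sigmatropic shift) hydroxylates C8, the only allylic carbon bearing hydrogen, and returns the double bond to C7=C14; the C8 configuration is of no consequence.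

Step 16
Reactants: 20 (2S,3S,6S,10R)-2,10-dibromo-3-chloro-3,11,11-trimethyl-7-methylidenespiro[5.5]undecan-8-ol
Product: 21 (2S,3S,6S,10R)-2,10-dibromo-3-chloro-3,11,11-trimethyl-7-methylidenespiro[5.5]undecan-8-one
Conditions: Dess–Martin periodinane, NaHCO3, CH2Cl2, 0 °C
Reagents that add atoms: none
Why: Buffered Dess–Martin oxidation gives the enone under non-basic conditions, which matters because the C10 bromide is now β to a carbonyl group.

Step 17
Reactants: 21 (2S,3S,6S,10R)-2,10-dibromo-3-chloro-3,11,11-trimethyl-7-methylidenespiro[5.5]undecan-8-one
Product: 23 (2S,3S,6S,9S,10S)-2,10-dibromo-3-chloro-3,11,11-trimethyl-7-methylidene-9-(phenylselanyl)spiro[5.5]undecan-8-one, via silyl dienol ether 22 (not isolated)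
Conditions: Me3SiOTf, Et3N, CH2Cl2, −78 °C; then PhSeCl, −78 °C
Reagents that add atoms: benzeneselenenyl chloride, Cl[Se]c1ccccc1
Why: Soft enolisation (silyl triflate and amine) forms the C8=C9 silyl enol ether without a free enolate, and the selenenyl chloride is taken up at C9 at low temperature. The C10–Br bond is pseudoequatorial, close to the nodal plane of the enol ether, which should hold back its ionisation, and attack anti to the axial C11 methyl should put selenium cis to the C10 hydrogen.

Step 18
Reactants: 23 (2S,3S,6S,9S,10S)-2,10-dibromo-3-chloro-3,11,11-trimethyl-7-methylidene-9-(phenylselanyl)spiro[5.5]undecan-8-one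
Product: 25 (2S,3S,6S)-2,10-dibromo-3-chloro-3,11,11-trimethyl-7-methylidenespiro[5.5]undec-9-en-8-one, via selenoxide 24 (not isolated)
Conditions: mCPBA (1.1 equiv), CH2Cl2, −78 to 0 °C
Reagents that add atoms: none
Why: Oxidation at selenium and selenoxide syn-elimination: the only β-hydrogen is the one on C10, so the double bond must form as C9=C10 and the bromine stays on the new sp2 carbon; the reaction runs below room temperature and needs no base.

## Compound list

1 | methyl acetoacetate | COC(=O)CC(C)=O | starting material
2 | prenyl bromide (1-bromo-3-methylbut-2-ene) | CC(C)=CCBr | starting material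
3 | methyl 7-methyl-3-oxooct-6-enoate | COC(=O)CC(=O)CCC=C(C)C | intermediate
4 | 2-(2-bromoethyl)-2-methyl-1,3-dioxolane | CC1(CCBr)OCCO1 | starting material
5 | methyl 7-methyl-2-[2-(2-methyl-1,3-dioxolan-2-yl)ethyl]-3-oxooct-6-enoate (racemic) | COC(=O)C(CCC1(C)OCCO1)C(=O)CCC=C(C)C | intermediate
6 | methyl (2Z)-7-methyl-2-[2-(2-methyl-1,3-dioxolan-2-yl)ethyl]-3-(trifluoromethanesulfonyloxy)octa-2,6-dienoate | COC(=O)/C(CCC1(C)OCCO1)=C(\OS(=O)(=O)C(F)(F)F)CCC=C(C)C | intermediate
7 | methyl (2E)-3,7-dimethyl-2-[2-(2-methyl-1,3-dioxolan-2-yl)ethyl]octa-2,6-dienoate | COC(=O)/C(CCC1(C)OCCO1)=C(\C)CCC=C(C)C | intermediate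
8 | (2E)-3,7-dimethyl-2-[2-(2-methyl-1,3-dioxolan-2-yl)ethyl]octa-2,6-dien-1-ol | OC/C(CCC1(C)OCCO1)=C(\C)CCC=C(C)C | intermediate
9 | (2E)-3,7-dimethyl-2-[2-(2-methyl-1,3-dioxolan-2-yl)ethyl]octa-2,6-dien-1-yl acetate | CC(C)=CCC/C(C)=C(/COC(C)=O)CCC1(C)OCCO1 | intermediate
10 | [(1S,3R)-3-bromo-2,2-dimethyl-6-methylidene-1-[2-(2-methyl-1,3-dioxolan-2-yl)ethyl]cyclohexyl]methyl acetate | C=C1CC[C@@H](Br)C(C)(C)[C@]1(COC(C)=O)CCC2(C)OCCO2 | intermediate
11 | [(1S,3R)-3-bromo-2,2-dimethyl-6-methylidene-1-[2-(2-methyl-1,3-dioxolan-2-yl)ethyl]cyclohexyl]methanol | C=C1CC[C@@H](Br)C(C)(C)[C@]1(CO)CCC2(C)OCCO2 | intermediate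
12 | (1S,3R)-3-bromo-2,2-dimethyl-6-methylidene-1-[2-(2-methyl-1,3-dioxolan-2-yl)ethyl]cyclohexane-1-carbaldehyde | C=C1CC[C@@H](Br)C(C)(C)[C@]1(C=O)CCC2(C)OCCO2 | intermediate
13 | (1S,3R)-3-bromo-2,2-dimethyl-6-methylidene-1-(3-oxobutyl)cyclohexane-1-carbaldehyde | C=C1CC[C@@H](Br)C(C)(C)[C@]1(C=O)CCC(C)=O | intermediate
14 | (6S,10R)-10-bromo-11,11-dimethyl-7-methylidenespiro[5.5]undec-1-en-3-one | C=C1CC[C@@H](Br)C(C)(C)[C@]12CCC(=O)C=C2 | intermediate
15 | (6S,10R)-10-bromo-11,11-dimethyl-7-methylidene-3-(triethylsilyloxy)spiro[5.5]undec-2-ene | C=C1CC[C@@H](Br)C(C)(C)[C@]12CCC(O[Si](CC)(CC)CC)=CC2 | intermediate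
16 | (2R,6S,10R)-2,10-dibromo-11,11-dimethyl-7-methylidenespiro[5.5]undecan-3-one | C=C1CC[C@@H](Br)C(C)(C)[C@]12CCC(=O)[C@H](Br)C2 | intermediate
17 | (2S,6S,10R)-2,10-dibromo-11,11-dimethyl-7-methylidenespiro[5.5]undecan-3-one | C=C1CC[C@@H](Br)C(C)(C)[C@]12CCC(=O)[C@@H](Br)C2 | intermediate
18 | (2S,3S,6S,10R)-2,10-dibromo-3,11,11-trimethyl-7-methylidenespiro[5.5]undecan-3-ol | C=C1CC[C@@H](Br)C(C)(C)[C@]12CC[C@](C)(O)[C@@H](Br)C2 | intermediate
19 | (2S,3S,6S,10R)-2,10-dibromo-3-chloro-3,11,11-trimethyl-7-methylidenespiro[5.5]undecane | C=C1CC[C@@H](Br)C(C)(C)[C@]12CC[C@](C)(Cl)[C@@H](Br)C2 | intermediate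
20 | (2S,3S,6S,10R)-2,10-dibromo-3-chloro-3,11,11-trimethyl-7-methylidenespiro[5.5]undecan-8-ol (both C8 epimers) | C=C1C(O)C[C@@H](Br)C(C)(C)[C@]12CC[C@](C)(Cl)[C@@H](Br)C2 | intermediate
21 | (2S,3S,6S,10R)-2,10-dibromo-3-chloro-3,11,11-trimethyl-7-methylidenespiro[5.5]undecan-8-one | C=C1C(=O)C[C@@H](Br)C(C)(C)[C@]12CC[C@](C)(Cl)[C@@H](Br)C2 | intermediate
22 | (2S,3S,6S,10R)-2,10-dibromo-3-chloro-3,11,11-trimethyl-7-methylidene-8-(trimethylsilyloxy)spiro[5.5]undec-8-ene | C=C1C(O[Si](C)(C)C)=C[C@@H](Br)C(C)(C)[C@]12CC[C@](C)(Cl)[C@@H](Br)C2 | intermediate
23 | (2S,3S,6S,9S,10S)-2,10-dibromo-3-chloro-3,11,11-trimethyl-7-methylidene-9-(phenylselanyl)spiro[5.5]undecan-8-one | C=C1C(=O)[C@H]([Se]c3ccccc3)[C@@H](Br)C(C)(C)[C@]12CC[C@](C)(Cl)[C@@H](Br)C2 | intermediate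
24 | (2S,3S,6S,9S,10S)-9-(benzeneseleninyl)-2,10-dibromo-3-chloro-3,11,11-trimethyl-7-methylidenespiro[5.5]undecan-8-one (either configuration at selenium) | C=C1C(=O)[C@H]([Se](=O)c3ccccc3)[C@@H](Br)C(C)(C)[C@]12CC[C@](C)(Cl)[C@@H](Br)C2 | intermediate
25 | (2S,3S,6S)-2,10-dibromo-3-chloro-3,11,11-trimethyl-7-methylidenespiro[5.5]undec-9-en-8-one | C=C1C(=O)C=C(Br)C(C)(C)[C@]12CC[C@](C)(Cl)[C@@H](Br)C2 | target

## Step count and least certain steps

Total: 18 steps, all in one linear sequence from 1; the longest linear sequence is 18 steps.

Step 7 (key step). The most likely failures are weak enantiofacial discrimination and proton loss from C8 in place of C14. Catalysts of this type were shaped for polyenes with aryl terminators, and uncatalysed bromination by NBS competes; an endocyclic trisubstituted alkene is a normal product of such cyclisations. Bromination at the tetrasubstituted alkene with acetate participation is a further drain. Fallback, from 9 back to 10: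
- Shi epoxidation of 9 at the terminal alkene (KHSO5, K2CO3 buffer), with the antipode of the fructose-derived ketone that gives the (S)-epoxide F1.
- Opening of F1 at C10 by bromide with inversion (Li2NiBr4, THF) to the (R)-bromohydrin F2.
- Trifluoroacetylation of the tertiary hydroxyl to the trifluoroacetate F3.
- Solvolysis of F3 in (CF3)2CHOH buffered with 2,6-di-tert-butylpyridine: the C10 bromine assists ionisation at C11 and gives the same bromonium ion with fixed configuration, which closes to 10 as in step 7.

This removes the dependence on the catalyst and on site selectivity, though not the question of which proton is lost.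

Step 17 (completed in step 18). The most likely failure is loss of the C10 bromide by β-elimination from the enol ether 22, or from any enolate formed in its place, because a leaving group β to the carbonyl is expelled as soon as the C–Br bond can align with the π system. The second is selenenylation on the face cis to bromine, which would leave no syn hydrogen for step 18. Fallback, from 20 to 25:
- Dehydration of 20 (Burgess reagent, benzene, 50 °C) to the diene F4, whose only allylic hydrogen is the one on C10.
- Schenck ene reaction with singlet oxygen (O2, tetraphenylporphyrin, light, CH2Cl2, 0 °C), which puts the hydroperoxide on C8 and the double bond at C9=C10, giving the hydroperoxide F5.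
- Dehydration of the secondary allylic hydroperoxide (Ac2O, pyridine) to 25.

No enol or enolate β to the sp3 bromide is formed on this path.

Step 14. The most likely failure is elimination from the chlorosulfite (towards C4 or C2) in place of substitution, since the equatorial bromine can assist ionisation only from a twist conformer. If the base is left out to speed ionisation, protonation of the C7=C14 alkene by HCl becomes the problem. Fallback, from 18 to 21: the tertiary alcohol is carried through ring B oxidation first. SeO2 with t-BuOOH gives the diol F6, and Dess–Martin periodinane, which oxidises only the secondary allylic hydroxyl, gives the hydroxy enone F7. Chlorine is then introduced with SOCl2 without base at −40 °C, which the conjugated alkene of F7 should tolerate, and this gives 21.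

Step 13. The most likely failure is poor facial selectivity of methyl delivery, since equatorial attack is the normal preference of methyl nucleophiles; semipinacol ring contraction of the aluminium alkoxide on warming is the second. Fallback, from 17 to 19: equatorial delivery is made the rule with MeTi(Oi-Pr)3, which should give the C3 epimer F8 (hydroxyl axial, cis to bromine). F8 is then ionised under neutral conditions (1-chloro-N,N,2-trimethylprop-1-en-1-amine, CH2Cl2, 0 °C); the C2 bromine bridges the cation on the face the leaving group has vacated, and chloride enters from the opposite face, with inversion at C3, to give 19.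

## Further compounds

F1 | step 7 | (2E)-5-[(2S)-3,3-dimethyloxiran-2-yl]-3-methyl-2-[2-(2-methyl-1,3-dioxolan-2-yl)ethyl]pent-2-en-1-yl acetate | CC1(C)O[C@H]1CC/C(C)=C(/COC(C)=O)CCC2(C)OCCO2
F2 | step 7 | (2E,6R)-6-bromo-7-hydroxy-3,7-dimethyl-2-[2-(2-methyl-1,3-dioxolan-2-yl)ethyl]oct-2-en-1-yl acetate | CC(C)(O)[C@H](Br)CC/C(C)=C(/COC(C)=O)CCC1(C)OCCO1
F3 | step 7 | (2E,6R)-6-bromo-3,7-dimethyl-2-[2-(2-methyl-1,3-dioxolan-2-yl)ethyl]-7-(trifluoroacetoxy)oct-2-en-1-yl acetate | CC(C)(OC(=O)C(F)(F)F)[C@H](Br)CC/C(C)=C(/COC(C)=O)CCC1(C)OCCO1
F4 | step 17 | (2S,3S,6S,10R)-2,10-dibromo-3-chloro-3,11,11-trimethyl-7-methylidenespiro[5.5]undec-8-ene | C=C1C=C[C@@H](Br)C(C)(C)[C@]12CC[C@](C)(Cl)[C@@H](Br)C2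
F5 | step 17 | (2S,3S,6S)-2,10-dibromo-3-chloro-8-hydroperoxy-3,11,11-trimethyl-7-methylidenespiro[5.5]undec-9-ene (both C8 epimers) | C=C1C(OO)C=C(Br)C(C)(C)[C@]12CC[C@](C)(Cl)[C@@H](Br)C2
F6 | step 14 | (2S,3S,6S,10R)-2,10-dibromo-3,11,11-trimethyl-7-methylidenespiro[5.5]undecane-3,8-diol (both C8 epimers) | C=C1C(O)C[C@@H](Br)C(C)(C)[C@]12CC[C@](C)(O)[C@@H](Br)C2
F7 | step 14 | (2S,3S,6S,10R)-2,10-dibromo-3-hydroxy-3,11,11-trimethyl-7-methylidenespiro[5.5]undecan-8-one | C=C1C(=O)C[C@@H](Br)C(C)(C)[C@]12CC[C@](C)(O)[C@@H](Br)C2
F8 | step 13 | (2S,3R,6S,10R)-2,10-dibromo-3,11,11-trimethyl-7-methylidenespiro[5.5]undecan-3-ol | C=C1CC[C@@H](Br)C(C)(C)[C@]12CC[C@@](C)(O)[C@@H](Br)C2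
A1 | alternative 1 | 10-bromo-7-hydroxy-3,7,11,11-tetramethylspiro[5.5]undeca-2,9-dien-8-one (C6 as in 25, hydroxyl on the face of C7 that reaches C3) | CC1=CC[C@@]2(CC1)[C@@](C)(O)C(=O)C=C(Br)C2(C)C
A2 | alternative 1 | 2,10-dibromo-3,7-epoxy-3,7,11,11-tetramethylspiro[5.5]undec-9-en-8-one (ether bridge from C7 to C3) | C[C@]12CC[C@]3(C[C@@H]1Br)[C@@](C)(O2)C(=O)C=C(Br)C3(C)C
A3 | alternative 2 | 2,2-dimethyl-3-oxocyclohexane-1-carbaldehyde (racemic) | O=CC1CCCC(=O)C1(C)C
A4 | alternative 2 | but-3-en-2-one | CC(=O)C=C
A5 | alternative 2 | 11,11-dimethylspiro[5.5]undec-1-ene-3,10-dione (single enantiomer at C6) | O=C1C=C[C@@]2(CC1)CCCC(=O)C2(C)C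
A6 | alternative 3 | 4-bromo-1-[3-bromo-4-chloro-4-methyl-1-(prop-1-en-2-yl)cyclohexyl]but-3-yn-2-one (ring stereocentres as in 25) | C=C(C)[C@@]1(CC(=O)C#CBr)CC[C@](C)(Cl)[C@@H](Br)C1
A7 | alternative 3 | 2,10-dibromo-3-chloro-3,11,11-trimethylspiro[5.5]undec-9-en-8-one (stereocentres as in 25) | O=C1C[C@@]2(CC[C@](C)(Cl)[C@@H](Br)C2)C(C)(C)C(Br)=C1
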